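The data are calculated for substances that don't exist.

The leftover of Wednesday's flask is its cold tail, the 1.33 min after the change of temperature. That tail can be reckoned apart, as a correction to the warm start.

| flask | starting material | coupling partner | free catalyst | temperature | remark | time |
|---|---|---|---|---|---|---|
| oak | 0.0050 M | 6.5 mM | 7.1 µM | −30 °C | run made earlier |  |
| alder | 0.0050 M | 6.5 mM | 14 µM | −10 °C | run made earlier |  |
| birch | 0.0028 M | 6.5 mM | 10 µM | −30 °C | run made earlier |  |
| Wednesday's | 0.0050 M | 6.50 mM | 10 µM |  | at 5 °C until 40 s, from then on at −25 °C | 2.0 min |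
| Tuesday's | 0.0030 M | 6.50 mM | 6.0 µM |  | at 5 °C throughout | 2.0 min |

| run | time / min | target / % |
|---|---|---|
| oak | 1.00 | 1.9 |
| oak | 1.33 | 2.5 |
| oak | 2.50 | 4.4 |
| oak | 4.00 | 5.9 |
| oak | 8.00 | 12.1 |
| oak | 12.0 | 16.3 |
| alder | 0.333 | 8.1 |
| alder | 0.833 | 16.9 |
| alder | 1.33 | 25.0 |
| alder | 2.00 | 35.6 |
| alder | 3.00 | 46.9 |
| alder | 4.00 | 55.6 |
| birch | 1.00 | 3.6 |
| birch | 3.00 | 9.0 |
| birch | 6.00 | 18.5 |
| birch | 8.00 | 23.5 |
| birch | 12.0 | 34.2 |

(standard deviation of a reading: 0.5 percentage points)

- in percentages every species weighs as the starting material in it: one side product counts as two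
- for target the crystals are counted in
- as a solid, counted per litre of solution: crystals
- on the list of suspects stand: starting material + catalyst intermediate A <-> catalyst intermediate B; catalyst intermediate B <-> free catalyst + target; crystals <-> target; coupling partner + free catalyst -> catalyst intermediate A; starting material + target -> side product

1. the winner by amount of target, in percent of the starting material charged; "neither" if no more than 2 percentage points parts them (Wednesday's / Tuesday's / neither)
2. how much target is there at the end, in percent of the starting material charged: Wednesday's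
3. how much target is there at the end, in percent of the starting material charged: Tuesday's

The measure is the turnover: target made per catalyst charged, per minute. Early readings give 12.4 min⁻¹ in the oak run and 8.40 min⁻¹ in the birch run, both at −30 °C. The alder run gives 72.5 min⁻¹ at −10 °C, but 49.6 min⁻¹ by its last reading. Equal steps in the logarithm per degree give a ladder reckoned here, fastest first:

5 °C: 272 min⁻¹

−10 °C: 72.5 min⁻¹

−25 °C: 19.3 min⁻¹

−30 °C: 12.4 min⁻¹

For Wednesday's, the top rung over 40 s gives:

warm part = turnover × time × [free catalyst] / [starting material] = 36.3%

The −25 °C rung over the rest gives: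

tail count = 25.7 turnovers

tail part = 5.14%

This tail count, the turnovers per catalyst after the change, is worth less than the warm part. The sum, 41.4%, stands here as a high estimate for Wednesday's, since the alder run slowed as it ran. In Tuesday's, the top rung over 2.0 min gives 109% of the charge, more than the charge itself, so that flask cannot stay on the rung. It stays warm longer than Wednesday's, and this reckoning picks Tuesday's.

The forecast names Tuesday's, with 35% for Wednesday's and 60% for Tuesday's, and holds that “partner depletion or target inhibition matters”.

The flasks give Tuesday's as the winner, with 28.1% for Wednesday's and 42.8% for Tuesday's.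

    starting material + catalyst intermediate A ⇌ catalyst intermediate B (K = 4500 M⁻¹, k = 1210 M⁻¹ s⁻¹, Ea = 37.0 kJ mol⁻¹, ΔH = −2.00 kJ mol⁻¹)
    catalyst intermediate B ⇌ free catalyst + target (K = 0.00303 M, k = 18.9 s⁻¹, Ea = 65.0 kJ mol⁻¹, ΔH = −31.0 kJ mol⁻¹)
    crystals ⇌ target, rate k3*(cs3 - [target]) while solid is left; crystals form when [target] > cs3 (solubility = 2.20 mM, k = 0.966 s⁻¹)
    coupling partner + free catalyst → catalyst intermediate A (k = 3910 M⁻¹ s⁻¹, Ea = 14.0 kJ mol⁻¹)
    starting material + target → side product (k = 0.885 M⁻¹ s⁻¹, Ea = 37.0 kJ mol⁻¹)
    (constants at 5 °C)

Wednesday's holds 24.4% target and 3.77% side product at the change, and 28.1% and 5.63% at the end. Each side product took one target and counts as two, so the tail made 4.6 percentage points of target, against 5.14% by the tail count. At the change of temperature, 0.667 min in, Wednesday's held 24.4% target, not the 36.3% of the warm part, with catalyst intermediate A, the resting state at that moment, at 65.8% of the catalyst.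

In a neighbour flask, Wednesday's recipe with 2.5 × 10⁻⁵ M of free catalyst, the tail count gives a tail part of 12.8%. That flask ends at 57.6%.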